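**Retrosynthetic overview**
- The target comes from its 5-O-methyl ether by chelation-controlled demethylation. The dihydropyranone ring is closed last by an alkaloid-catalysed cis-selective oxa-Michael addition of an ortho-tigloyl phenol.
- That phenol comes from a tigloylated dihydrocoumarin by lactone methanolysis and C-prenylation in one pot. The tigloyl group is put in by phenol-directed acylation.
- The dihydrocoumarin comes from a 3-propylindan-1-one by Baeyer–Villiger ring expansion (aryl C-to-O 1,2-shift). This step creates the third ring oxygen and unmasks the hexanoate chain.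
- The indanone comes from a resorcinol-derived dihydrocoumarin by an acid-mediated acyl shift. That lactone is made by a new enantioselective carbene-catalysed annulation of resorcinol with (E)-hex-2-enal, which sets the side-chain centre.
- Ring order: benzene ring (bought), first lactone, five-membered ketone, ring-expanded lactone (opened later), dihydropyranone.

Assumption: the sense of induction of the two chiral catalysts is taken from their closest analogues; if experiment shows the opposite, the mirror-image carbene precatalyst or quinidine is used.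

Step 1
Reactants: 1 resorcinol; 2 (E)-hex-2-enal
Product: 3 (S)-7-hydroxy-4-propylchroman-2-one
Conditions: chiral aminoindanol-derived N-mesityl triazolium tetrafluoroborate (10 mol%), 3,3',5,5'-tetra-tert-butyldiphenoquinone (1.1 equiv), DABCO (20 mol%), 4 Å MS, THF, rt; 1 in 3-fold excess
Reagents that add atoms: none
Why: Proposed new method: the carbene adds to 2 and the quinone oxidises the Breslow intermediate to a catalyst-bound α,β-unsaturated acyl azolium, which resorcinol attacks through C4 (ortho to one OH, para to the other) in a Friedel–Crafts-type conjugate addition on the face left open by the indane wall, after which the neighbouring OH is acylated to close the lactone and release the carbene, so the benzylic centre is set as (S) by catalyst control; the closest known reaction type is the oxidative N-heterocyclic-carbene annulation of enals with naphthols and 1,3-dicarbonyl compounds, not yet shown for resorcinol itself with a β-alkyl enal.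

Step 2
Reactants: 3 (S)-7-hydroxy-4-propylchroman-2-one
Product: 4 (S)-7-methoxy-4-propylchroman-2-one
Conditions: MeI (1.5 equiv), K2CO3 (1.5 equiv), dry acetone, rt to 40 °C
Reagents that add atoms: iodomethane, CI
Why: Williamson O-methylation of the only free phenol under anhydrous weakly basic conditions that leave lactone and stereocentre untouched; it marks the oxygen para to the side chain so that only an ortho oxygen is free later.

Step 3
Reactants: 4 (S)-7-methoxy-4-propylchroman-2-one
Product: 5 (S)-4-hydroxy-6-methoxy-3-propyl-2,3-dihydro-1H-inden-1-one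
Conditions: TfOH (10 equiv), 1,2-dichloroethane, 60 °C
Reagents that add atoms: none
Why: Acid-mediated Fries-type acyl shift in which the protonated aryl ester opens to a tethered acylium ion that can reach only the ring carbon ortho to the side chain (intramolecular Friedel–Crafts acylation, five-membered ring) and frees the phenol; the stereocentre is not involved and stays (S).

Step 4
Reactants: 5 (S)-4-hydroxy-6-methoxy-3-propyl-2,3-dihydro-1H-inden-1-one
Product: 6 (S)-5-hydroxy-7-methoxy-4-propylchroman-2-one
Conditions: mCPBA (1.3 equiv), TFA (cat.), CH2Cl2, 0 °C to rt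
Reagents that add atoms: 3-chloroperoxybenzoic acid (mCPBA), O=C(OO)c1cccc(Cl)c1
Why: Baeyer–Villiger oxidation in which the aryl carbon of the Criegee adduct migrates from carbon to oxygen in preference to CH2 (as known for 1-indanones), a 1,2-shift that expands the five-membered ketone to the six-membered lactone and completes the 1,3,5-trioxygenated ring while the propyl-bearing centre is a spectator and stays (S).

Step 5
Reactants: 6 (S)-5-hydroxy-7-methoxy-4-propylchroman-2-one; 7 (E)-2-methylbut-2-enoyl chloride (tigloyl chloride)
Product: 8 (S)-5-hydroxy-7-methoxy-6-[(E)-2-methylbut-2-enoyl]-4-propylchroman-2-one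
Conditions: TiCl4 (2.2 equiv), CH2Cl2, 0 °C to rt; aq. HCl work-up
Reagents that add atoms: none
Why: Phenol-directed Friedel–Crafts acylation through the titanium phenoxide (Fries-type delivery) goes to the only carbon ortho to the free OH and gives the chelated ortho-hydroxyaryl enone with E geometry retained, without touching lactone, methyl ether or stereocentre.

Step 6
Reactants: 8 (S)-5-hydroxy-7-methoxy-6-[(E)-2-methylbut-2-enoyl]-4-propylchroman-2-one; 9 1-bromo-3-methylbut-2-ene (prenyl bromide)
Product: 11 methyl (S)-3-[2,6-dihydroxy-4-methoxy-3-((E)-2-methylbut-2-enoyl)-5-(3-methylbut-2-en-1-yl)phenyl]hexanoate, via ring-opened methyl ester 10 (not isolated)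
Conditions: NaOMe (3 equiv), MeOH, 0 °C, 30 min; then 9 (1.1 equiv), 0 °C, 2 h; poured into cold 1 M HCl
Reagents that add atoms: methanol (as NaOMe/MeOH), CO
Why: Methoxide transesterifies the aryl lactone to the methyl ester bis-phenoxide, whose only unsubstituted ring carbon is C-alkylated by prenyl bromide (C-alkylation of a phloroglucinol-type phenoxide in protic solvent), while excess methoxide holds the enone as the open bis-phenoxide (as for 2'-hydroxychalcones in strong base) so that no uncontrolled ring closure occurs before the cold acid quench.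

Step 7
Reactants: 11 methyl (S)-3-[2,6-dihydroxy-4-methoxy-3-((E)-2-methylbut-2-enoyl)-5-(3-methylbut-2-en-1-yl)phenyl]hexanoate
Product: 12 methyl (S)-3-[(2R,3S)-7-hydroxy-5-methoxy-2,3-dimethyl-6-(3-methylbut-2-en-1-yl)-4-oxochroman-8-yl]hexanoate
Conditions: (−)-quinine (30 mol%), chlorobenzene, 15 °C to rt, 2–4 d
Reagents that add atoms: none
Why: Cinchona-alkaloid-catalysed asymmetric intramolecular oxa-Michael addition (6-endo), known for ortho-tigloyl hydroxycoumarins: the quinuclidine ion-pairs the only phenol next to the enone (the other flank is OMe, so one regioisomer), its addition sets C2 as (R), and kinetic protonation of the enolate by the quinuclidinium sets C3 as (S), giving the cis-2,3-dimethyl ring under catalyst control independent of the remote side-chain centre.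

Step 8
Reactants: 12 methyl (S)-3-[(2R,3S)-7-hydroxy-5-methoxy-2,3-dimethyl-6-(3-methylbut-2-en-1-yl)-4-oxochroman-8-yl]hexanoate
Product: 13 methyl (S)-3-[(2R,3S)-5,7-dihydroxy-2,3-dimethyl-6-(3-methylbut-2-en-1-yl)-4-oxochroman-8-yl]hexanoate (CNP0068017.4)
Conditions: BCl3 (3 equiv), CH2Cl2, −78 °C to −30 °C, 1 h; MeOH quench, 0 °C
Reagents that add atoms: none
Why: Chelation-controlled Lewis-acid ether cleavage in which BCl3 bridges the C4 carbonyl and the peri 5-methoxy oxygen so that chloride removes only this methyl group at low temperature, and the non-basic conditions with a methanol quench keep the methyl ester, the prenyl group and the base-sensitive cis C2/C3 centres intact.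

**Compound list**
1 | resorcinol | Oc1cccc(O)c1 | starting material
2 | (E)-hex-2-enal | CCC/C=C/C=O | starting material
3 | (S)-7-hydroxy-4-propylchroman-2-one | CCC[C@H]1CC(=O)Oc2cc(O)ccc12 | intermediate
4 | (S)-7-methoxy-4-propylchroman-2-one | CCC[C@H]1CC(=O)Oc2cc(OC)ccc12 | intermediate
5 | (S)-4-hydroxy-6-methoxy-3-propyl-2,3-dihydro-1H-inden-1-one | CCC[C@H]1CC(=O)c2cc(OC)cc(O)c12 | intermediate
6 | (S)-5-hydroxy-7-methoxy-4-propylchroman-2-one | CCC[C@H]1CC(=O)Oc2cc(OC)cc(O)c12 | intermediate
7 | (E)-2-methylbut-2-enoyl chloride (tigloyl chloride) | C/C=C(\C)C(Cl)=O | starting material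
8 | (S)-5-hydroxy-7-methoxy-6-[(E)-2-methylbut-2-enoyl]-4-propylchroman-2-one | CCC[C@H]1CC(=O)Oc2cc(OC)c(C(=O)/C(C)=C/C)c(O)c12 | intermediate
9 | 1-bromo-3-methylbut-2-ene (prenyl bromide) | CC(C)=CCBr | starting material
10 | methyl (S)-3-[2,6-dihydroxy-4-methoxy-3-((E)-2-methylbut-2-enoyl)phenyl]hexanoate (present as its sodium phenoxide, not isolated) | CCC[C@@H](CC(=O)OC)c1c(O)cc(OC)c(C(=O)/C(C)=C/C)c1O | intermediate
11 | methyl (S)-3-[2,6-dihydroxy-4-methoxy-3-((E)-2-methylbut-2-enoyl)-5-(3-methylbut-2-en-1-yl)phenyl]hexanoate | CCC[C@@H](CC(=O)OC)c1c(O)c(CC=C(C)C)c(OC)c(C(=O)/C(C)=C/C)c1O | intermediate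
12 | methyl (S)-3-[(2R,3S)-7-hydroxy-5-methoxy-2,3-dimethyl-6-(3-methylbut-2-en-1-yl)-4-oxochroman-8-yl]hexanoate | CCC[C@@H](CC(=O)OC)c1c(O)c(CC=C(C)C)c(OC)c2c1O[C@H](C)[C@H](C)C2=O | intermediate
13 | methyl (S)-3-[(2R,3S)-5,7-dihydroxy-2,3-dimethyl-6-(3-methylbut-2-en-1-yl)-4-oxochroman-8-yl]hexanoate | CCC[C@@H](CC(=O)OC)c1c(O)c(CC=C(C)C)c(O)c2c1O[C@H](C)[C@H](C)C2=O | target

**Step count:** 8 steps in total; longest linear sequence 8 steps.

**Steps most likely to fail**

Step 1 (the new carbene annulation) may stop at O-acylation of resorcinol or give low enantioselectivity. The fallback uses known chemistry and sets out from 1. Hydroarylation and lactonisation of 1 with hex-2-ynoic acid (Pd(OAc)2 cat., TFA, rt) gives 7-hydroxy-4-propyl-2H-chromen-2-one F1. Methylation (MeI, K2CO3, acetone) gives 7-methoxy-4-propyl-2H-chromen-2-one F2. Copper hydride asymmetric 1,4-reduction of the coumarin (Cu(OAc)2 cat., the DTBM-SEGPHOS enantiomer that gives the (S) product, diethoxymethylsilane, t-BuOH, toluene, then acidic work-up) delivers 4, where the route is rejoined.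

Step 3 (acyl shift to the indanone) requires acylation at a ring carbon meta to both oxygens, so intermolecular acylation at activated positions may compete. The fallback sets out from 4 and replaces the acyl shift by a classical cyclisation of an open-chain acid whose phenol is capped. Aqueous NaOH opens the lactone and MsCl sulfonylates the phenoxide, giving after acidification (S)-3-[4-methoxy-2-(methylsulfonyloxy)phenyl]hexanoic acid F3. Eaton's reagent (P2O5 in MsOH, 50 °C) cyclises it to (S)-6-methoxy-1-oxo-3-propyl-2,3-dihydro-1H-inden-4-yl methanesulfonate F4. NaOH in aqueous MeOH removes the sulfonate and returns to the route at 5.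

Step 6 (one-pot methanolysis and C-prenylation) may give O-prenyl ethers or some racemic ring closure. The fallback sets out from 8 and avoids base altogether. Iodination para to the chelated phenol (NIS, cat. TFA, MeCN, 0 °C) gives (S)-5-hydroxy-8-iodo-7-methoxy-6-[(E)-2-methylbut-2-enoyl]-4-propylchroman-2-one F5. Stille coupling with tributyl(3-methylbut-2-en-1-yl)stannane (Pd(PPh3)4, DMF, 70 °C) gives (S)-5-hydroxy-7-methoxy-6-[(E)-2-methylbut-2-enoyl]-8-(3-methylbut-2-en-1-yl)-4-propylchroman-2-one F6. Acid-catalysed methanolysis of the lactone (MeOH, cat. H2SO4, rt) returns to the route at 11.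

**Further compounds**
F1 | step 1 | 7-hydroxy-4-propyl-2H-chromen-2-one | CCCC1=CC(=O)Oc2cc(O)ccc12
F2 | step 1 | 7-methoxy-4-propyl-2H-chromen-2-one | CCCC1=CC(=O)Oc2cc(OC)ccc12
F3 | step 3 | (S)-3-[4-methoxy-2-(methylsulfonyloxy)phenyl]hexanoic acid | CCC[C@@H](CC(=O)O)c1ccc(OC)cc1OS(C)(=O)=O
F4 | step 3 | (S)-6-methoxy-1-oxo-3-propyl-2,3-dihydro-1H-inden-4-yl methanesulfonate | CCC[C@H]1CC(=O)c2cc(OC)cc(OS(C)(=O)=O)c12
F5 | step 6 | (S)-5-hydroxy-8-iodo-7-methoxy-6-[(E)-2-methylbut-2-enoyl]-4-propylchroman-2-one | CCC[C@H]1CC(=O)Oc2c(I)c(OC)c(C(=O)/C(C)=C/C)c(O)c12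
F6 | step 6 | (S)-5-hydroxy-7-methoxy-6-[(E)-2-methylbut-2-enoyl]-8-(3-methylbut-2-en-1-yl)-4-propylchroman-2-one | CCC[C@H]1CC(=O)Oc2c(CC=C(C)C)c(OC)c(C(=O)/C(C)=C/C)c(O)c12
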